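**Retrosynthetic overview**
- The target is unveiled by hydrogenolysis of five O-benzyl ethers; the 7-OMe is carried from the start.
- The two identical side chains are attached last, by a twofold Negishi benzyl–aryl coupling of an (S)-6,8-dibromoflavanone with one benzylzinc reagent (itself from a Suzuki-built diarylmethane).
- Ring C is closed onto the purchased ring A by an invertive intramolecular Mitsunobu etherification (O1–C2), with the C4 ketone masked as a 1,3-dithiane.
- The carbinol precursor comes from a lithiated aryl dithiane opening (S)-styrene oxide; the epoxide comes from a ketoreductase reduction of phenacyl chloride, which sets the only stereocentre.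
- Ring order: ring A (bought) → ring C (Mitsunobu) → side-chain rings (cross-coupling).

Assumption: the SMILES is taken as authoritative; its single stereocentre is C2 of a flavanone and is S.

**Step 1**
Reactants: 1 2-chloro-1-phenylethan-1-one (phenacyl chloride)
Product: 2 (1S)-2-chloro-1-phenylethan-1-ol
Conditions: anti-Prelog ketoreductase (NADPH-dependent alcohol dehydrogenase, Lactobacillus kefir type), NADP+ (cat.), i-PrOH (15% v/v), phosphate buffer pH 7, MgSO4 (1 mM), 30 °C
Reagents that add atoms: none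
Why: Ketoreductase-catalysed asymmetric carbonyl reduction delivers hydride from NADPH to one face of the prochiral ketone and sets the (S)-carbinol centre in typically >99% ee, with isopropanol recycling the cofactor.

**Step 2**
Reactants: 2 (1S)-2-chloro-1-phenylethan-1-ol
Product: 3 (2S)-2-phenyloxirane ((S)-styrene oxide)
Conditions: NaOH (2 M aq), MTBE, 20 °C
Reagents that add atoms: none
Why: Halohydrin ring closure (intramolecular Williamson etherification) displaces the primary chloride, so the stereocentre is not touched and stays S.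

**Step 3**
Reactants: 4 5-methoxybenzene-1,3-diol (5-methoxyresorcinol)
Product: 5 1-methoxy-3,5-bis(methoxymethoxy)benzene
Conditions: NaH, MOMCl, DMF, 0 °C → rt
Reagents that add atoms: chloromethyl methyl ether (MOMCl), COCCl
Why: Williamson-type O-alkylation of both phenoxides installs MOM ethers that protect the phenols and act as strong directing groups for the next metalation.

**Step 4**
Reactants: 5 1-methoxy-3,5-bis(methoxymethoxy)benzene
Product: 7 4-methoxy-2,6-bis(methoxymethoxy)benzaldehyde, via aryllithium 6 (not isolated)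
Conditions: n-BuLi, TMEDA, THF, 0 °C; then DMF, 0 °C → rt; H2O
Reagents that add atoms: N,N-dimethylformamide, CN(C)C=O
Why: Directed ortho-metalation takes place at the position flanked by the two MOM ethers and formylation of the aryllithium with DMF gives the symmetric aldehyde as a single regioisomer.

**Step 5**
Reactants: 7 4-methoxy-2,6-bis(methoxymethoxy)benzaldehyde
Product: 8 2,6-dihydroxy-4-methoxybenzaldehyde
Conditions: HCl (cat.), MeOH, 40 °C
Reagents that add atoms: none
Why: Acid-catalysed acetal exchange removes the MOM ethers, which would not survive the Lewis acid and thiol of the next step.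

**Step 6**
Reactants: 8 2,6-dihydroxy-4-methoxybenzaldehyde
Product: 9 2-(1,3-dithian-2-yl)-5-methoxybenzene-1,3-diol
Conditions: HS(CH2)3SH, BF3·OEt2 (cat.), CH2Cl2, 0 °C → rt
Reagents that add atoms: propane-1,3-dithiol, SCCCS
Why: Lewis acid-catalysed dithioacetalisation turns the aldehyde into a 1,3-dithiane, the Corey–Seebach acyl-anion equivalent that later also masks the C4 ketone.

**Step 7**
Reactants: 9 2-(1,3-dithian-2-yl)-5-methoxybenzene-1,3-diol
Product: 10 2-[4-methoxy-2,6-bis(methoxymethoxy)phenyl]-1,3-dithiane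
Conditions: NaH, MOMCl, DMF, 0 °C → rt
Reagents that add atoms: chloromethyl methyl ether (MOMCl), COCCl
Why: Williamson-type O-alkylation re-masks both phenols as base-stable MOM ethers so that the dithiane C2–H is the most acidic site left for n-BuLi.

**Step 8**
Reactants: 10 2-[4-methoxy-2,6-bis(methoxymethoxy)phenyl]-1,3-dithiane; 3 (2S)-2-phenyloxirane
Product: 12 (1R)-2-{2-[4-methoxy-2,6-bis(methoxymethoxy)phenyl]-1,3-dithian-2-yl}-1-phenylethan-1-ol, via lithiated dithiane 11 (not isolated)
Conditions: n-BuLi, THF, −78 → −20 °C; then 3, −20 °C → rt; H2O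
Reagents that add atoms: none
Why: Corey–Seebach alkylation in which the 2-lithio-1,3-dithiane opens the epoxide by SN2 attack at the unsubstituted carbon, so the stereocentre is retained and its descriptor becomes R only because the CH2 group now ranks below phenyl in the Cahn–Ingold–Prelog order.

**Step 9**
Reactants: 12 (1R)-2-{2-[4-methoxy-2,6-bis(methoxymethoxy)phenyl]-1,3-dithian-2-yl}-1-phenylethan-1-ol
Product: 13 2-{2-[(2R)-2-hydroxy-2-phenylethyl]-1,3-dithian-2-yl}-5-methoxybenzene-1,3-diol
Conditions: HCl (1.25 M in MeOH), 25 → 40 °C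
Reagents that add atoms: none
Why: Acid-catalysed MOM cleavage frees the two equivalent phenols, while the dithiane and the unactivated secondary benzylic alcohol do not ionise under these mild conditions.

**Step 10**
Reactants: 13 2-{2-[(2R)-2-hydroxy-2-phenylethyl]-1,3-dithian-2-yl}-5-methoxybenzene-1,3-diol
Product: 14 (2S)-7-methoxy-2-phenyl-2,3-dihydrospiro[chromene-4,2'-[1,3]dithian]-5-ol
Conditions: PPh3, DIAD, THF (0.02 M), 0 °C → rt
Reagents that add atoms: none
Why: Intramolecular Mitsunobu etherification closes ring C by SN2 attack of either equivalent phenol on the oxyphosphonium with inversion (R → S), the dithiane blocking the E1cB loss of water to a chalcone that a free ketone would allow.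

**Step 11**
Reactants: 14 (2S)-7-methoxy-2-phenyl-2,3-dihydrospiro[chromene-4,2'-[1,3]dithian]-5-ol
Product: 15 (2S)-5-(benzyloxy)-7-methoxy-2-phenyl-2,3-dihydrospiro[chromene-4,2'-[1,3]dithiane]
Conditions: BnBr, K2CO3, DMF, 50 °C
Reagents that add atoms: benzyl bromide, BrCc1ccccc1
Why: Williamson etherification of the remaining phenol is done while C4 is still a dithioketal, so base cannot enolise or open ring C and C2 cannot racemise.

**Step 12**
Reactants: 15 (2S)-5-(benzyloxy)-7-methoxy-2-phenyl-2,3-dihydrospiro[chromene-4,2'-[1,3]dithiane]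
Product: 16 (2S)-5-(benzyloxy)-7-methoxy-2-phenylchroman-4-one
Conditions: MeI, CaCO3, MeCN/H2O (4:1), 50 °C
Reagents that add atoms: water, O
Why: Alkylative dithiane hydrolysis (S-methylation, then hydrolysis of the aryl-stabilised thionium ion) unmasks the ketone under near-neutral conditions that leave C2 untouched.

**Step 13**
Reactants: 16 (2S)-5-(benzyloxy)-7-methoxy-2-phenylchroman-4-one
Product: 17 (2S)-5-(benzyloxy)-6,8-dibromo-7-methoxy-2-phenylchroman-4-one
Conditions: NBS (2.2 equiv), DMF, 0 °C → rt, dark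
Reagents that add atoms: N-bromosuccinimide, O=C1CCC(=O)N1Br
Why: Electrophilic aromatic bromination takes the only two free positions of ring A, each ortho or para to three oxygen substituents, under non-basic conditions.

**Step 14**
Reactants: 18 5-bromo-2-hydroxybenzaldehyde
Product: 19 2-(benzyloxy)-5-bromobenzaldehyde
Conditions: BnBr, K2CO3, DMF, 60 °C
Reagents that add atoms: benzyl bromide, BrCc1ccccc1
Why: Williamson etherification protects the phenol as the benzyl ether that is removed only in the last step.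

**Step 15**
Reactants: 19 2-(benzyloxy)-5-bromobenzaldehyde
Product: 20 2-(benzyloxy)-5-(4,4,5,5-tetramethyl-1,3,2-dioxaborolan-2-yl)benzaldehyde
Conditions: B2pin2, Pd(dppf)Cl2 (3 mol %), KOAc, 1,4-dioxane, 90 °C
Reagents that add atoms: bis(pinacolato)diboron, CC1(C)OB(OC1(C)C)B1OC(C)(C)C(C)(C)O1
Why: Miyaura borylation converts the aryl bromide into the pinacol boronate with the non-enolisable aldehyde tolerated.

**Step 16**
Reactants: 21 [2-(benzyloxy)phenyl]methanol
Product: 22 1-(benzyloxy)-2-(bromomethyl)benzene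
Conditions: PBr3, CH2Cl2, 0 °C
Reagents that add atoms: phosphorus tribromide, BrP(Br)Br
Why: Bromination of a primary benzylic alcohol through its phosphite ester by SN2 displacement is fast and clean.

**Step 17**
Reactants: 20 2-(benzyloxy)-5-(4,4,5,5-tetramethyl-1,3,2-dioxaborolan-2-yl)benzaldehyde; 22 1-(benzyloxy)-2-(bromomethyl)benzene
Product: 23 2-(benzyloxy)-5-[2-(benzyloxy)benzyl]benzaldehyde
Conditions: Pd(PPh3)4 (3 mol %), K2CO3, DME/H2O (4:1), 80 °C
Reagents that add atoms: none
Why: Suzuki–Miyaura coupling of an aryl boronate with a benzylic bromide forms the diarylmethane para to the benzyloxy group with no regiochemical ambiguity.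

**Step 18**
Reactants: 23 2-(benzyloxy)-5-[2-(benzyloxy)benzyl]benzaldehyde
Product: 24 {2-(benzyloxy)-5-[2-(benzyloxy)benzyl]phenyl}methanol
Conditions: NaBH4, MeOH/THF, 0 °C
Reagents that add atoms: none
Why: Borohydride reduction of the aldehyde gives the primary benzylic alcohol without touching the benzyl ethers.

**Step 19**
Reactants: 24 {2-(benzyloxy)-5-[2-(benzyloxy)benzyl]phenyl}methanol
Product: 25 1-(benzyloxy)-4-[2-(benzyloxy)benzyl]-2-(chloromethyl)benzene
Conditions: SOCl2, CH2Cl2, 0 °C → rt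
Reagents that add atoms: thionyl chloride, O=S(Cl)Cl
Why: Chlorodehydroxylation through the chlorosulfite gives the benzylic chloride needed for direct zinc insertion.

**Step 20**
Reactants: 25 1-(benzyloxy)-4-[2-(benzyloxy)benzyl]-2-(chloromethyl)benzene (2.8 equiv); 17 (2S)-5-(benzyloxy)-6,8-dibromo-7-methoxy-2-phenylchroman-4-one
Product: 27 (2S)-5-(benzyloxy)-6,8-bis{2-(benzyloxy)-5-[2-(benzyloxy)benzyl]benzyl}-7-methoxy-2-phenylchroman-4-one, via benzylzinc chloride 26 (not isolated)
Conditions: 25, Zn dust, LiCl, THF, 25 °C; then 17, Pd(OAc)2 (5 mol %), SPhos (10 mol %), THF, 50 °C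
Reagents that add atoms: none
Why: Twofold Negishi coupling, in which SPhos-ligated zerovalent palladium inserts into both hindered C–Br bonds and the base-free benzylzinc reagent tolerates the ketone and cannot open ring C, so C2 keeps its configuration.

**Step 21**
Reactants: 27 (2S)-5-(benzyloxy)-6,8-bis{2-(benzyloxy)-5-[2-(benzyloxy)benzyl]benzyl}-7-methoxy-2-phenylchroman-4-one
Product: 28 (2S)-5-hydroxy-6,8-bis[2-hydroxy-5-(2-hydroxybenzyl)benzyl]-7-methoxy-2-phenylchroman-4-one (target)
Conditions: H2 (1 atm), Pd/C (10 wt %), EtOAc/MeOH, rt, stopped at full conversion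
Reagents that add atoms: none
Why: Catalytic hydrogenolysis removes all five O-benzyl groups under neutral conditions that leave the methyl ether, the diarylmethanes and the flavanone C2 centre intact.

**Compound list**
1 | 2-chloro-1-phenylethan-1-one | O=C(CCl)c1ccccc1 | starting material
2 | (1S)-2-chloro-1-phenylethan-1-ol | O[C@H](CCl)c1ccccc1 | intermediate
3 | (2S)-2-phenyloxirane | c1ccccc1[C@H]1CO1 | intermediate
4 | 5-methoxybenzene-1,3-diol | COc1cc(O)cc(O)c1 | starting material
5 | 1-methoxy-3,5-bis(methoxymethoxy)benzene | COCOc1cc(OC)cc(OCOC)c1 | intermediate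
6 | [4-methoxy-2,6-bis(methoxymethoxy)phenyl]lithium | [Li]c1c(OCOC)cc(OC)cc1OCOC | intermediate
7 | 4-methoxy-2,6-bis(methoxymethoxy)benzaldehyde | O=Cc1c(OCOC)cc(OC)cc1OCOC | intermediate
8 | 2,6-dihydroxy-4-methoxybenzaldehyde | O=Cc1c(O)cc(OC)cc1O | intermediate
9 | 2-(1,3-dithian-2-yl)-5-methoxybenzene-1,3-diol | COc1cc(O)c(C2SCCCS2)c(O)c1 | intermediate
10 | 2-[4-methoxy-2,6-bis(methoxymethoxy)phenyl]-1,3-dithiane | COCOc1cc(OC)cc(OCOC)c1C1SCCCS1 | intermediate
11 | 2-lithio-2-[4-methoxy-2,6-bis(methoxymethoxy)phenyl]-1,3-dithiane | [Li]C1(c2c(OCOC)cc(OC)cc2OCOC)SCCCS1 | intermediate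
12 | (1R)-2-{2-[4-methoxy-2,6-bis(methoxymethoxy)phenyl]-1,3-dithian-2-yl}-1-phenylethan-1-ol | O[C@H](CC1(c2c(OCOC)cc(OC)cc2OCOC)SCCCS1)c1ccccc1 | intermediate
13 | 2-{2-[(2R)-2-hydroxy-2-phenylethyl]-1,3-dithian-2-yl}-5-methoxybenzene-1,3-diol | O[C@H](CC1(c2c(O)cc(OC)cc2O)SCCCS1)c1ccccc1 | intermediate
14 | (2S)-7-methoxy-2-phenyl-2,3-dihydrospiro[chromene-4,2'-[1,3]dithian]-5-ol | COc1cc(O)c2c(c1)O[C@H](c1ccccc1)CC23SCCCS3 | intermediate
15 | (2S)-5-(benzyloxy)-7-methoxy-2-phenyl-2,3-dihydrospiro[chromene-4,2'-[1,3]dithiane] | COc1cc(OCc4ccccc4)c2c(c1)O[C@H](c1ccccc1)CC23SCCCS3 | intermediate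
16 | (2S)-5-(benzyloxy)-7-methoxy-2-phenylchroman-4-one | COc1cc(OCc3ccccc3)c2c(c1)O[C@H](c1ccccc1)CC2=O | intermediate
17 | (2S)-5-(benzyloxy)-6,8-dibromo-7-methoxy-2-phenylchroman-4-one | COc1c(Br)c(OCc3ccccc3)c2c(c1Br)O[C@H](c1ccccc1)CC2=O | intermediate
18 | 5-bromo-2-hydroxybenzaldehyde | O=Cc1cc(Br)ccc1O | starting material
19 | 2-(benzyloxy)-5-bromobenzaldehyde | O=Cc1cc(Br)ccc1OCc1ccccc1 | intermediate
20 | 2-(benzyloxy)-5-(4,4,5,5-tetramethyl-1,3,2-dioxaborolan-2-yl)benzaldehyde | O=Cc1cc(B2OC(C)(C)C(C)(C)O2)ccc1OCc1ccccc1 | intermediate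
21 | [2-(benzyloxy)phenyl]methanol | OCc1ccccc1OCc1ccccc1 | starting material
22 | 1-(benzyloxy)-2-(bromomethyl)benzene | BrCc1ccccc1OCc1ccccc1 | intermediate
23 | 2-(benzyloxy)-5-[2-(benzyloxy)benzyl]benzaldehyde | O=Cc1cc(Cc2ccccc2OCc2ccccc2)ccc1OCc1ccccc1 | intermediate
24 | {2-(benzyloxy)-5-[2-(benzyloxy)benzyl]phenyl}methanol | OCc1cc(Cc2ccccc2OCc2ccccc2)ccc1OCc1ccccc1 | intermediate
25 | 1-(benzyloxy)-4-[2-(benzyloxy)benzyl]-2-(chloromethyl)benzene | ClCc1cc(Cc2ccccc2OCc2ccccc2)ccc1OCc1ccccc1 | intermediate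
26 | {2-(benzyloxy)-5-[2-(benzyloxy)benzyl]benzyl}zinc chloride | Cl[Zn]Cc1cc(Cc2ccccc2OCc2ccccc2)ccc1OCc1ccccc1 | intermediate
27 | (2S)-5-(benzyloxy)-6,8-bis{2-(benzyloxy)-5-[2-(benzyloxy)benzyl]benzyl}-7-methoxy-2-phenylchroman-4-one | COc1c(Cc2cc(Cc3ccccc3OCc3ccccc3)ccc2OCc2ccccc2)c(OCc2ccccc2)c2c(c1Cc1cc(Cc3ccccc3OCc3ccccc3)ccc1OCc1ccccc1)O[C@H](c1ccccc1)CC2=O | intermediate
28 | (2S)-5-hydroxy-6,8-bis[2-hydroxy-5-(2-hydroxybenzyl)benzyl]-7-methoxy-2-phenylchroman-4-one | COc1c(Cc2cc(Cc3ccccc3O)ccc2O)c(O)c2c(c1Cc1cc(Cc3ccccc3O)ccc1O)O[C@H](c1ccccc1)CC2=O | target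

**Totals**
Total step count: 21.
Longest linear sequence: 13 steps (steps 3–13, 20 and 21, from 5-methoxyresorcinol 4).

**Steps most likely to fail, with fallbacks**

Step 8 (opening of epoxide 3 by the hindered anion 11). The di-ortho-substituted dithiane anion may react sluggishly or attack the benzylic carbon. The fallback reaches the same carbinol without a dithiane carbanion; it sets out from aldehyde 7 and comes back at 12. Ohira–Bestmann homologation of 7 (dimethyl (1-diazo-2-oxopropyl)phosphonate, K2CO3, MeOH) gives 2-ethynyl-5-methoxy-1,3-bis(methoxymethoxy)benzene F1. Acyl Sonogashira coupling with benzoyl chloride (PdCl2(PPh3)2, CuI, Et3N, THF) gives 3-[4-methoxy-2,6-bis(methoxymethoxy)phenyl]-1-phenylprop-2-yn-1-one F2. Double conjugate addition of propane-1,3-dithiol (NaOMe, MeOH/CH2Cl2) places both sulfurs on the aryl-bearing carbon and gives 2-{2-[4-methoxy-2,6-bis(methoxymethoxy)phenyl]-1,3-dithian-2-yl}-1-phenylethan-1-one F3. An (R)-selective ketoreductase from a bulky-ketone panel then reduces the phenyl ketone of F3 to 12; if no enzyme accepts F3, transfer hydrogenation with RuCl(p-cymene)[(R,R)-TsDPEN] and HCO2H/Et3N is the chemical stand-in.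

Step 10 (Mitsunobu closure). Styrene-type elimination or partial loss of ee through a benzylic ion pair is possible. The fallback sets C2 by catalytic asymmetric conjugate addition to a chromone; it sets out from 5 and comes back at 16. Aryllithium 6, made as in step 4, is quenched with N-methoxy-N-methylacetamide to give 1-[4-methoxy-2,6-bis(methoxymethoxy)phenyl]ethan-1-one F4. HCl in MeOH gives 1-(2,6-dihydroxy-4-methoxyphenyl)ethan-1-one F5. DMF dimethyl acetal (toluene, 90 °C) gives (E)-1-(2,6-dihydroxy-4-methoxyphenyl)-3-(dimethylamino)prop-2-en-1-one F6, which closes in aqueous HCl to 5-hydroxy-7-methoxy-4H-chromen-4-one F7. BnBr and K2CO3 in DMF give 5-(benzyloxy)-7-methoxy-4H-chromen-4-one F8. Addition of phenylboronic acid under Pd(OCOCF3)2 and the pyridine–oxazoline ligand (R)-t-BuPyOX (NH4PF6, H2O, 1,2-dichloroethane, 60 °C) then gives 16. The ligand antipode is the one predicted to give 2S from the facial model for cyclic enones and must be confirmed by chiral HPLC and optical rotation.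

Step 20 (twofold Negishi coupling on a hexasubstituted ring). The reaction may stall at the monobenzylated bromide or give protodebromination. The fallback attaches the side chains by electrophilic aromatic substitution; it sets out from 14 and comes back at 28. Hydrolysis of 14 as in step 12 (MeI, CaCO3, MeCN/H2O) gives (2S)-5-hydroxy-7-methoxy-2-phenylchroman-4-one F9, whose free 5-OH makes C6 and C8 strongly nucleophilic. Friedel–Crafts benzylation with 2.2 equiv of benzylic alcohol 24 (Sc(OTf)3 10 mol %, MeNO2/CH2Cl2, rt, or ZnCl2 in dioxane) gives (2S)-6,8-bis{2-(benzyloxy)-5-[2-(benzyloxy)benzyl]benzyl}-5-hydroxy-7-methoxy-2-phenylchroman-4-one F10. Hydrogenolysis as in step 21 gives 28; the ee must be re-checked because Lewis acid can open ring C.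

**Further compounds**
F1 | step 8 | 2-ethynyl-5-methoxy-1,3-bis(methoxymethoxy)benzene | C#Cc1c(OCOC)cc(OC)cc1OCOC
F2 | step 8 | 3-[4-methoxy-2,6-bis(methoxymethoxy)phenyl]-1-phenylprop-2-yn-1-one | O=C(C#Cc1c(OCOC)cc(OC)cc1OCOC)c1ccccc1
F3 | step 8 | 2-{2-[4-methoxy-2,6-bis(methoxymethoxy)phenyl]-1,3-dithian-2-yl}-1-phenylethan-1-one | O=C(CC1(c2c(OCOC)cc(OC)cc2OCOC)SCCCS1)c1ccccc1
F4 | step 10 | 1-[4-methoxy-2,6-bis(methoxymethoxy)phenyl]ethan-1-one | CC(=O)c1c(OCOC)cc(OC)cc1OCOC
F5 | step 10 | 1-(2,6-dihydroxy-4-methoxyphenyl)ethan-1-one | CC(=O)c1c(O)cc(OC)cc1O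
F6 | step 10 | (E)-1-(2,6-dihydroxy-4-methoxyphenyl)-3-(dimethylamino)prop-2-en-1-one | CN(C)/C=C/C(=O)c1c(O)cc(OC)cc1O
F7 | step 10 | 5-hydroxy-7-methoxy-4H-chromen-4-one | COc1cc(O)c2c(c1)occc2=O
F8 | step 10 | 5-(benzyloxy)-7-methoxy-4H-chromen-4-one | COc1cc(OCc3ccccc3)c2c(c1)occc2=O
F9 | step 20 | (2S)-5-hydroxy-7-methoxy-2-phenylchroman-4-one | COc1cc(O)c2c(c1)O[C@H](c1ccccc1)CC2=O
F10 | step 20 | (2S)-6,8-bis{2-(benzyloxy)-5-[2-(benzyloxy)benzyl]benzyl}-5-hydroxy-7-methoxy-2-phenylchroman-4-one | COc1c(Cc2cc(Cc3ccccc3OCc3ccccc3)ccc2OCc2ccccc2)c(O)c2c(c1Cc1cc(Cc3ccccc3OCc3ccccc3)ccc1OCc1ccccc1)O[C@H](c1ccccc1)CC2=O
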